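**Retrosynthetic overview**
- The C2-symmetric tetraene is cut at both ring–diene bonds: two identical cyclohexenyl triflates are joined one after the other to a four-carbon (E,E)-dienyl linchpin that carries tin at one end and a masked boron (MIDA boronate) at the other (Stille, then Suzuki–Miyaura coupling with the silyl ethers removed in the last pot).
- Each oxirane is opened retrosynthetically at its C–O bonds: catalyst-controlled Shi epoxidation of the homoprenyl olefin at the triflate stage, where the ring olefin is electron-poor.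
- The triflate comes from anti-selective copper-catalysed conjugate addition of a homoprenyl Grignard reagent to (S)-4-silyloxy-3-methylcyclohexenone, with triflation of the regiodefined enolate.
- Key disconnection: the ring C4–O bond, made by a new enantioselective γ-C–H oxygenation of 3-methylcyclohex-2-enone; the quaternary centre is relayed from it.
- Ring order: both cyclohexene rings come intact from the starting enone; the only rings formed are the two oxiranes, one per half, before the halves are joined.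

Assumption: in step 1 the (S,S)-ligand gives the S-benzoate, as it does with cyclohexene; if the sense proves opposite, the (R,R)-ligand is used.

**Step 1**
Reactants: 1 3-methylcyclohex-2-en-1-one (5 equiv, excess recovered)
Product: 3 (4S)-4-hydroxy-3-methylcyclohex-2-en-1-one, via benzoate 2 (not isolated)
Conditions: Cu(MeCN)4PF6 (5 mol%), (S,S)-2,2'-(propane-2,2-diyl)bis(4-tert-butyl-4,5-dihydro-1,3-oxazole) (6 mol%), PhCO3t-Bu (1 equiv, limiting), MeCN, 0 °C, 72 h; then K2CO3 (0.3 equiv), MeOH, 0 °C
Reagents that add atoms: tert-butyl peroxybenzoate, CC(C)(C)OOC(=O)c1ccccc1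
Why: Proposed new method: monovalent copper reduces the perester to a divalent copper benzoate and a tert-butoxyl radical, which abstracts the weakest C–H of 1 (the secondary, allylic ring γ-C4–H) to give a 1-oxapentadienyl radical; this is captured by the bisoxazoline-bound copper benzoate, and C–O reductive elimination from trivalent copper at the γ-terminus (conjugation retained) sets C4 as S, after which mild methanolysis frees the alcohol; the closest known reaction is the copper/bisoxazoline Kharasch–Sosnovsky allylic acyloxylation of cycloalkenes, not yet shown at the γ-methylene of a conjugated enone.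

**Step 2**
Reactants: 3 (4S)-4-hydroxy-3-methylcyclohex-2-en-1-one
Product: 4 (4S)-3-methyl-4-(triethylsilyloxy)cyclohex-2-en-1-one
Conditions: Et3SiCl, imidazole, CH2Cl2, 0 °C → rt
Reagents that add atoms: chlorotriethylsilane, CC[Si](Cl)(CC)CC
Why: Imidazole-mediated silyl ether formation protects the secondary allylic alcohol under conditions too mild to dehydrate or isomerise the γ-hydroxy enone, and no stereocentre is touched.

**Step 3**
Reactants: 4 (4S)-3-methyl-4-(triethylsilyloxy)cyclohex-2-en-1-one; 5 5-bromo-2-methylpent-2-ene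
Product: 8 (3S,4S)-3-methyl-3-(4-methylpent-3-en-1-yl)-4-(triethylsilyloxy)cyclohex-1-en-1-yl trifluoromethanesulfonate, via alkylmagnesium bromide 6 (not isolated), via bromomagnesium enolate 7 (not isolated)
Conditions: 5 (2 equiv), Mg, THF, rt; then CuBr·SMe2 (20 mol%), 4, THF, −78 → −30 °C; then N-(5-chloropyridin-2-yl)-N-(trifluoromethylsulfonyl)trifluoromethanesulfonamide, −78 °C → rt
Reagents that add atoms: N-(5-chloropyridin-2-yl)-1,1,1-trifluoro-N-(trifluoromethylsulfonyl)methanesulfonamide (Comins' reagent), FC(F)(F)S(=O)(=O)N(c1ccc(Cl)cn1)S(=O)(=O)C(F)(F)F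
Why: Copper-catalysed conjugate addition of the Grignard reagent (Kharasch type) occurs on the enone face anti to the C4 silyloxy group, so the quaternary centre C3 is set S (chain trans to oxygen, methyl cis), and the regiodefined enolate is trapped on oxygen as the enol triflate (Comins triflation), fixing the ring olefin next to the quaternary carbon.

**Step 4**
Reactants: 8 (3S,4S)-3-methyl-3-(4-methylpent-3-en-1-yl)-4-(triethylsilyloxy)cyclohex-1-en-1-yl trifluoromethanesulfonate
Product: 9 (3S,4S)-3-{2-[(2R)-3,3-dimethyloxiran-2-yl]ethyl}-3-methyl-4-(triethylsilyloxy)cyclohex-1-en-1-yl trifluoromethanesulfonate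
Conditions: 1,2:4,5-di-O-isopropylidene-β-D-erythro-2,3-hexodiulo-2,6-pyranose (Shi ketone, 30 mol%), KHSO5 (as 2KHSO5·KHSO4·K2SO4), K2CO3, Bu4NHSO4 (cat.), MeCN/CH2(OMe)2/aq Na2B4O7 buffer, 0 °C
Reagents that add atoms: potassium peroxymonosulfate, [K+].[O-]S(=O)(=O)OO
Why: In this Shi asymmetric epoxidation the chiral dioxirane attacks only the electron-rich trisubstituted side-chain olefin (the enol triflate olefin is electron-poor) through the spiro transition state, which with the D-fructose-derived ketone gives the R oxirane.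

**Step 5**
Reactants: 10 (E)-1,2-bis(tributylstannyl)ethene (3 equiv, excess recovered); 11 2-[(E)-2-bromoethenyl]-6-methyl-1,3,6,2-dioxazaborocane-4,8-dione ((E)-(2-bromoethenyl)boronic acid MIDA ester)
Product: 12 6-methyl-2-[(1E,3E)-4-(tributylstannyl)buta-1,3-dien-1-yl]-1,3,6,2-dioxazaborocane-4,8-dione
Conditions: Pd2(dba)3 (2.5 mol%), tri(2-furyl)phosphine (10 mol%), DMF, 45 °C, dark
Reagents that add atoms: none
Why: Stille coupling of the alkenyl bromide with one tin terminus of the bis-stannane goes with retention at both olefins and gives the E,E-diene; the excess of 10 suppresses reaction at the second tin, and the tetracoordinate boron of the MIDA boronate does not transmetalate under anhydrous conditions.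

**Step 6**
Reactants: 9 (3S,4S)-3-{2-[(2R)-3,3-dimethyloxiran-2-yl]ethyl}-3-methyl-4-(triethylsilyloxy)cyclohex-1-en-1-yl trifluoromethanesulfonate; 12 6-methyl-2-[(1E,3E)-4-(tributylstannyl)buta-1,3-dien-1-yl]-1,3,6,2-dioxazaborocane-4,8-dione
Product: 13 2-{(1E,3E)-4-[(3S,4S)-3-{2-[(2R)-3,3-dimethyloxiran-2-yl]ethyl}-3-methyl-4-(triethylsilyloxy)cyclohex-1-en-1-yl]buta-1,3-dien-1-yl}-6-methyl-1,3,6,2-dioxazaborocane-4,8-dione
Conditions: Pd2(dba)3 (2.5 mol%), AsPh3 (20 mol%), LiCl (3 equiv), anhydrous DMF, 40 °C, dark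
Reagents that add atoms: none
Why: Migita–Kosugi–Stille coupling of the alkenyl triflate (oxidative addition to zerovalent palladium, tin-to-palladium transmetalation with retention) attaches the first ring to the tin end of the linchpin, while the MIDA boronate stays masked; chloride turns the tin by-product into mild Bu3SnCl, so the oxirane and silyl ether are not exposed to a tin triflate, and no stereocentre is touched.

**Step 7**
Reactants: 13 2-{(1E,3E)-4-[(3S,4S)-3-{2-[(2R)-3,3-dimethyloxiran-2-yl]ethyl}-3-methyl-4-(triethylsilyloxy)cyclohex-1-en-1-yl]buta-1,3-dien-1-yl}-6-methyl-1,3,6,2-dioxazaborocane-4,8-dione; 9 (3S,4S)-3-{2-[(2R)-3,3-dimethyloxiran-2-yl]ethyl}-3-methyl-4-(triethylsilyloxy)cyclohex-1-en-1-yl trifluoromethanesulfonate (1.2 equiv)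
Product: 15 (1S,1'S,2S,2'S)-4,4'-[(1E,3E)-buta-1,3-diene-1,4-diyl]bis(2-{2-[(2R)-3,3-dimethyloxiran-2-yl]ethyl}-2-methylcyclohex-3-en-1-ol), via bis-silyl ether 14 (not isolated)
Conditions: Pd(OAc)2 (5 mol%), 2-dicyclohexylphosphino-2',6'-dimethoxybiphenyl (10 mol%), aq K3PO4 (3 M, 7.5 equiv), dioxane, 60 °C, dark; extractive work-up; then Bu4NF/AcOH (1:1), THF, 0 °C → rt
Reagents that add atoms: none
Why: In this Suzuki–Miyaura coupling aqueous phosphate hydrolyses the MIDA boronate slowly to the dienylboronic acid, which couples with the second alkenyl triflate with retention at every olefin and so closes the C2-symmetric E,E-tetraene; acetic-acid-buffered fluoride then cleaves both triethylsilyl ethers without generating a free alkoxide that could open the oxiranes.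

**Compound list**
1 | 3-methylcyclohex-2-en-1-one | CC1=CC(=O)CCC1 | starting material
2 | (1S)-2-methyl-4-oxocyclohex-2-en-1-yl benzoate | O=C1C=C(C)[C@@H](OC(=O)c2ccccc2)CC1 | intermediate
3 | (4S)-4-hydroxy-3-methylcyclohex-2-en-1-one | O=C1C=C(C)[C@@H](O)CC1 | intermediate
4 | (4S)-3-methyl-4-(triethylsilyloxy)cyclohex-2-en-1-one | O=C1C=C(C)[C@@H](O[Si](CC)(CC)CC)CC1 | intermediate
5 | 5-bromo-2-methylpent-2-ene | CC(C)=CCCBr | starting material
6 | (4-methylpent-3-en-1-yl)magnesium bromide | CC(C)=CCC[Mg]Br | intermediate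
7 | bromomagnesium (3S,4S)-3-methyl-3-(4-methylpent-3-en-1-yl)-4-(triethylsilyloxy)cyclohex-1-en-1-olate | Br[Mg]OC1=C[C@](C)(CCC=C(C)C)[C@@H](O[Si](CC)(CC)CC)CC1 | intermediate
8 | (3S,4S)-3-methyl-3-(4-methylpent-3-en-1-yl)-4-(triethylsilyloxy)cyclohex-1-en-1-yl trifluoromethanesulfonate | FC(F)(F)S(=O)(=O)OC1=C[C@](C)(CCC=C(C)C)[C@@H](O[Si](CC)(CC)CC)CC1 | intermediate
9 | (3S,4S)-3-{2-[(2R)-3,3-dimethyloxiran-2-yl]ethyl}-3-methyl-4-(triethylsilyloxy)cyclohex-1-en-1-yl trifluoromethanesulfonate | FC(F)(F)S(=O)(=O)OC1=C[C@](C)(CC[C@H]2OC2(C)C)[C@@H](O[Si](CC)(CC)CC)CC1 | intermediate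
10 | (E)-1,2-bis(tributylstannyl)ethene | CCCC[Sn](CCCC)(CCCC)/C=C/[Sn](CCCC)(CCCC)CCCC | starting material
11 | 2-[(E)-2-bromoethenyl]-6-methyl-1,3,6,2-dioxazaborocane-4,8-dione ((E)-(2-bromoethenyl)boronic acid MIDA ester) | Br/C=C/B1OC(=O)CN(C)CC(=O)O1 | starting material
12 | 6-methyl-2-[(1E,3E)-4-(tributylstannyl)buta-1,3-dien-1-yl]-1,3,6,2-dioxazaborocane-4,8-dione | CCCC[Sn](CCCC)(CCCC)/C=C/C=C/B1OC(=O)CN(C)CC(=O)O1 | intermediate
13 | 2-{(1E,3E)-4-[(3S,4S)-3-{2-[(2R)-3,3-dimethyloxiran-2-yl]ethyl}-3-methyl-4-(triethylsilyloxy)cyclohex-1-en-1-yl]buta-1,3-dien-1-yl}-6-methyl-1,3,6,2-dioxazaborocane-4,8-dione | CN1CC(=O)OB(/C=C/C=C/C2=C[C@](C)(CC[C@H]3OC3(C)C)[C@@H](O[Si](CC)(CC)CC)CC2)OC(=O)C1 | intermediate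
14 | (1E,3E)-1,4-bis[(3S,4S)-3-{2-[(2R)-3,3-dimethyloxiran-2-yl]ethyl}-3-methyl-4-(triethylsilyloxy)cyclohex-1-en-1-yl]buta-1,3-diene | CC1(C)O[C@@H]1CC[C@@]1(C)C=C(/C=C/C=C/C2=C[C@](C)(CC[C@H]3OC3(C)C)[C@@H](O[Si](CC)(CC)CC)CC2)CC[C@@H]1O[Si](CC)(CC)CC | intermediate
15 | (1S,1'S,2S,2'S)-4,4'-[(1E,3E)-buta-1,3-diene-1,4-diyl]bis(2-{2-[(2R)-3,3-dimethyloxiran-2-yl]ethyl}-2-methylcyclohex-3-en-1-ol) | CC1(C)O[C@@H]1CC[C@@]1(C)C=C(/C=C/C=C/C2=C[C@](C)(CC[C@H]3OC3(C)C)[C@@H](O)CC2)CC[C@@H]1O | target

**Total step count:** 7.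
**Longest linear sequence:** 6 steps (1 → 3 → 4 → 8 → 9 → 13 → 15, that is steps 1, 2, 3, 4, 6 and 7); step 5 is a one-step side branch from 10 and 11.

**Steps most likely to fail, with fallbacks**

Step 1 (the proposed new γ-oxygenation). The risks are hydrogen abstraction at the methyl group or at C6 instead of C4, C–O formation at the α-terminus, and modest enantioselectivity. Any shortfall in enantiomeric purity is partly corrected in steps 6 and 7, because joining two halves channels the minor series mainly into separable diastereomers. The fallback uses known chemistry and runs from 1 back to 3. Acid-catalysed ketalisation of 1 with ethylene glycol (p-TsOH, benzene, Dean–Stark) moves the olefin out of conjugation and gives 7-methyl-1,4-dioxaspiro[4.5]dec-7-ene F1. Shi epoxidation of this trisubstituted ring olefin, with the enantiomer of the ketone used in step 4, gives (1R,6S)-1-methylspiro[7-oxabicyclo[4.1.0]heptane-3,2'-[1,3]dioxolane] F2. Mild hydrolysis (PPTS, wet acetone, then Et3N) unmasks the ketone, and β-elimination of the oxirane oxygen from the methyl-bearing carbon delivers 3 with the C4–O bond untouched.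

Step 3 (quaternary centre next to a silyloxy-bearing carbon, and triflation of a magnesium enolate). The risks are slow addition at the hindered β-carbon, competing 1,2-addition, and incomplete O-triflation. The fallback runs from 4 back to 8 and separates the two events. The copper-catalysed addition of 6 is run with Me3SiCl as a silyl accelerator, and the product is isolated as the silyl enol ether triethyl{[(1S,2S)-2-methyl-2-(4-methylpent-3-en-1-yl)-4-(trimethylsilyloxy)cyclohex-3-en-1-yl]oxy}silane F3. The lithium enolate is then regenerated regiospecifically with MeLi (THF, 0 °C) and triflated with PhNTf2 to give 8.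

Step 7 (slow-release coupling on a light- and acid-sensitive polyene). The risks are protodeboronation of the released dienylboronic acid, hydrolysis of the triflate in the aqueous base, and loss of the tetraene or its epoxy alcohol units on work-up. The fallback runs from 9 back to 14 and builds the diene as C2 + C2 with tin chemistry only, so 12 and 13 are not needed. Stille coupling of 9 with an excess of commercial 10 (Pd2(dba)3, AsPh3, LiCl, DMF) gives tributyl{(E)-2-[(3S,4S)-3-{2-[(2R)-3,3-dimethyloxiran-2-yl]ethyl}-3-methyl-4-(triethylsilyloxy)cyclohex-1-en-1-yl]ethenyl}stannane F4. Half of this material is treated with I2 (CH2Cl2, NaHCO3, 0 °C), and iododestannylation with retention gives {[(1S,2S)-2-{2-[(2R)-3,3-dimethyloxiran-2-yl]ethyl}-4-[(E)-2-iodoethenyl]-2-methylcyclohex-3-en-1-yl]oxy}triethylsilane F5. Stille coupling of F4 with F5 (Pd2(dba)3, AsPh3, N-methylpyrrolidone, rt, dark) forms the central bond and gives 14, which is desilylated with buffered Bu4NF as in step 7.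

**Further compounds**
F1 | step 1 | 7-methyl-1,4-dioxaspiro[4.5]dec-7-ene | CC1=CCCC2(C1)OCCO2
F2 | step 1 | (1R,6S)-1-methylspiro[7-oxabicyclo[4.1.0]heptane-3,2'-[1,3]dioxolane] | O1CCOC12C[C@@]3(C)O[C@H]3CC2
F3 | step 3 | triethyl{[(1S,2S)-2-methyl-2-(4-methylpent-3-en-1-yl)-4-(trimethylsilyloxy)cyclohex-3-en-1-yl]oxy}silane | C[Si](C)(C)OC1=C[C@](C)(CCC=C(C)C)[C@@H](O[Si](CC)(CC)CC)CC1
F4 | step 7 | tributyl{(E)-2-[(3S,4S)-3-{2-[(2R)-3,3-dimethyloxiran-2-yl]ethyl}-3-methyl-4-(triethylsilyloxy)cyclohex-1-en-1-yl]ethenyl}stannane | CCCC[Sn](CCCC)(CCCC)/C=C/C1=C[C@](C)(CC[C@H]2OC2(C)C)[C@@H](O[Si](CC)(CC)CC)CC1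
F5 | step 7 | {[(1S,2S)-2-{2-[(2R)-3,3-dimethyloxiran-2-yl]ethyl}-4-[(E)-2-iodoethenyl]-2-methylcyclohex-3-en-1-yl]oxy}triethylsilane | I/C=C/C1=C[C@](C)(CC[C@H]2OC2(C)C)[C@@H](O[Si](CC)(CC)CC)CC1
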